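C7–C8–C9(O) of ring B (C1, C5–C10) is read as a 1-siloxycyclopropane and C10=C1 as its vinyl group. C5–C6 is a terminal alkyne tied to C1 by the ring A atoms C2–C3–C4.
Key disconnection: C1–C5 and C6–C7, made in one rhodium-catalysed intramolecular (5+2) cycloaddition that opens the C7–C9 cyclopropane bond. Ring A closes first, ring B second, and C4 steers the new quaternary C1.
Precursor: C1–C5, C15 and the isopropyl carbinol come from (S)-terpinen-4-ol. The alkene is moved next to C4, the ring is cut there with loss of one CH, and the non-enolisable C5 aldehyde is homologated to the alkyne. The methyl ketone arm is grown to an E-enone, and its 2-siloxydiene is cyclopropanated.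
Endgame: C9 enol ether to ketone (ketal), hydroboration of C5=C6 for H5 and O6, C6 acylation, C8 methylenation. C9 is then reduced and inverted, because hydride is expected anti to C15. Desilylation comes last.
Key step: step 10

Numbering and faces: C1 (quaternary, methyl C15), C4 (isopropyl carbinol), C5 (ring-fusion CH), C6 (acyloxy), C8 (=C14), C9 (carbinol). Ring A = C1–C5; ring B = C1, C5–C10. β is the face of C15. The same numbers are used in monocyclic 1–8, whose ring is C1, Cx, C5, C4, C3, C2; Cx is the alkene CH of 1 and is later excised.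
Assumption: (S)-(+)-terpinen-4-ol is bought in an enantiomerically pure grade; its C4 is the only source of absolute configuration.

Step 1
Reactants: 1 (S)-terpinen-4-ol
Product: 2 (S)-terpinen-4-yl triethylsilyl ether
Conditions: TESOTf, 2,6-lutidine, CH2Cl2, 0 °C
Reagents that add atoms: triethylsilyl triflate, CC[Si](CC)(CC)OS(=O)(=O)C(F)(F)F
Why: A silyl triflate with a hindered pyridine base silylates even a tertiary alcohol (silyl ether protection) without touching C4, and the ether keeps O4 out of the later glycol-type cleavage.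

Step 2
Reactants: 2 (S)-terpinen-4-yl triethylsilyl ether
Product: 3 C1–Cx epoxide of 2 with the oxirane oxygen trans to the silyloxy group
Conditions: mCPBA, CH2Cl2, 0 °C
Reagents that add atoms: 3-chloroperbenzoic acid, OOC(=O)c1cccc(Cl)c1
Why: Prilezhaev epoxidation of the only alkene, with the peracid expected anti to the pseudo-axial silyloxy group; the face has no consequence because C1 is later flattened and Cx excised, so a minor cis epoxide converges on 9.

Step 3
Reactants: 3 C1–Cx epoxide
Product: 6 tertiary allylic alcohol (C1–OH trans to O4; Cx=C5 alkene), via hydroxy selenide 4 (not isolated), via selenoxide 5 (not isolated)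
Conditions: (PhSe)2, NaBH4, EtOH, 78 °C; then 30% H2O2, THF, 0 °C → rt
Reagents that add atoms: none
Why: Selenolate opens the epoxide by SN2 at the less substituted Cx, and the selenoxide syn-elimination can only run toward the C5 hydrogens (organoselenium epoxide-to-allylic-alcohol transposition), which places the alkene on the carbon next to C4.

Step 4
Reactants: 6 tertiary allylic alcohol
Product: 9 (R)-2-isopropyl-5-oxo-2-(triethylsilyloxy)hexanal (C5 aldehyde and C1 methyl ketone), via ozonide 7 (not isolated), via hydroxy dialdehyde 8 (not isolated)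
Conditions: O3, CH2Cl2, −78 °C; Me2S, −78 °C → rt; NaIO4, THF–H2O, rt
Reagents that add atoms: ozone, [O-][O+]=O
Why: Criegee ozonolysis cuts Cx=C5 and Malaprade cleavage of the tertiary α-hydroxy aldehyde expels Cx as formic acid and leaves the C1 ketone; the C5 aldehyde has no α-hydrogen, so it can neither enolise nor lose the β-silyloxy group, and silylated O4 protects the C4–C5 bond from periodate.

Step 5
Reactants: 9 keto aldehyde; 10 dimethyl (1-diazo-2-oxopropyl)phosphonate (Ohira–Bestmann reagent)
Product: 11 (R)-5-ethynyl-6-methyl-5-(triethylsilyloxy)heptan-2-one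
Conditions: 10, NaOMe, THF, −78 °C; then 9, −78 °C → 0 °C
Reagents that add atoms: dimethyl (1-diazo-2-oxopropyl)phosphonate, COP(=O)(OC)C(=[N+]=[N-])C(C)=O
Why: Seyferth–Gilbert homologation, in which the pre-formed diazophosphonate anion adds to the aldehyde much faster than to the methyl ketone and the alkylidene carbene gives the terminal alkyne (C6) by 1,2-hydrogen shift, while the cold, weakly basic medium holds back the aldol of the 1,5-keto aldehyde.

Step 6
Reactants: 11 alkynyl ketone; 12 diethyl [2-(methoxy(methyl)amino)-2-oxoethyl]phosphonate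
Product: 13 (2E,6R)-6-ethynyl-N-methoxy-N,3,7-trimethyl-6-(triethylsilyloxy)oct-2-enamide
Conditions: 12, NaH, THF, 0 °C; then 11, 0 → 45 °C; E isomer separated by chromatography
Reagents that add atoms: diethyl [2-(methoxy(methyl)amino)-2-oxoethyl]phosphonate, CCOP(=O)(CC(=O)N(C)OC)OCC
Why: Horner–Wadsworth–Emmons olefination, run only now that no aldehyde competes, puts the carboxamide trans to the longer C2 chain (E-C1=C10) under the usual reversible-addition control, and the alkyne C–H is too weak an acid to quench the stabilised anion.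

Step 7
Reactants: 13 Weinreb enamide; 14 methylmagnesium bromide
Product: 16 (3E,7R)-7-ethynyl-4,8-dimethyl-7-(triethylsilyloxy)non-3-en-2-one, via magnesium hemiaminal chelate 15 (not isolated)
Conditions: MeMgBr (2.5 equiv), THF, 0 °C; aq NH4Cl
Reagents that add atoms: methylmagnesium bromide, C[Mg]Br
Why: Weinreb ketone synthesis, in which the first equivalent only deprotonates the alkyne and the chelated tetrahedral adduct stops a second addition until work-up, so the methyl ketone (C8) forms with the E alkene intact.

Step 8
Reactants: 16 E-enone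
Product: 17 (R,E)-2-(tert-butyldimethylsilyloxy)-1,3-diene of 16 (C8H2=C9(OTBS)–C10H=C1)
Conditions: TBSOTf, Et3N, CH2Cl2, 0 °C
Reagents that add atoms: tert-butyldimethylsilyl triflate, CC(C)(C)[Si](C)(C)OS(=O)(=O)C(F)(F)F
Why: Soft enolisation of a methyl enone with a silyl triflate and a tertiary amine removes the α′ methyl hydrogen and gives the cross-conjugated silyl dienol ether, under conditions that leave the alkyne C–H and the tertiary silyl ether alone.

Step 9
Reactants: 17 2-siloxydiene; 18 diiodomethane
Product: 19 yne–vinylcyclopropane (O4 triethylsilyl; O9 tert-butyldimethylsilyl; E-C1=C10; 4R)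
Conditions: Et2Zn, CH2I2, CH2Cl2, 0 °C
Reagents that add atoms: diiodomethane, ICI
Why: Simmons–Smith cyclopropanation (Furukawa variant) picks the electron-rich 1,1-disubstituted enol ether alkene over the trisubstituted C1=C10 alkene and the alkyne, and unlike a titanium-mediated cyclopropanol synthesis from an ester it involves no low-valent metal that would bind the alkyne.

Step 10
Reactants: 19 yne–vinylcyclopropane
Product: 20 (1R,4R)-bicyclo[5.3.0]decadiene with C5=C6 and the C9=C10 silyl enol ether
Conditions: [Rh(CO)2Cl]2 (5 mol %), ClCH2CH2Cl (0.02 M), 80 °C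
Reagents that add atoms: none
Why: Monovalent rhodium binds the alkyne and the vinylcyclopropane and opens the strained C7–C9 bond, helped by the donor siloxy group on C9, to a trivalent σ-alkyl/π-allyl rhodacyclohexene (C7–Rh, allyl C9–C10–C1). The tethered alkyne then inserts at the allyl terminus C1, forming C1–C5 and closing ring A in the exo mode through the three-atom tether (C5 in the ring, C6 outside it), and reductive elimination from the eight-membered rhodacycle joins C6(sp2) to C7(sp3) and closes the seven-membered ring B, leaving C5=C6 and the C9=C10 enol ether. The closest known reaction type is the rhodium-catalysed intramolecular (5+2) cycloaddition of alkyne-tethered vinylcyclopropanes, known for terminal alkynes, for 1-oxygenated cyclopropanes and, in few cases, for alkene termini that become angular-methyl quaternary carbons. C1 is the only new stereocentre and C4 its only control element: in the envelope-like five-membered insertion transition state the isopropyl group should take the outer pseudo-equatorial place on the face away from the C1 methyl, so that only the slim C4–O bond is 1,3-syn to that methyl, which leads to (1R); this 1,3-induction may be moderate and the C1 epimer would be removed by chromatography. As to the other selectivities, the two cyclopropane CH2 groups are equivalent so either cleavage gives the same product, the E alkene keeps the tether trans to the cyclopropane and the 1-siloxy group favours the reactive s-cis conformer, dilution holds back alkyne oligomerisation, and the neutral medium spares the tertiary propargylic silyl ether.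

Step 11
Reactants: 20 bicyclic diene
Product: 21 C9 ketone (C5=C6 and O4 silyl ether kept)
Conditions: Bu4NF, AcOH (1:1), THF, −20 °C
Reagents that add atoms: none
Why: Buffered fluoride cleaves a silyl enol ether far faster than a crowded tertiary triethylsilyl ether (fluoride desilylation), avoids the acid that would ionise the tertiary allylic C4–O bond, and leaves an alkene that has no path into conjugation.

Step 12
Reactants: 21 C9 ketone
Product: 22 C9 ethylene ketal
Conditions: (TMSOCH2)2, TMSOTf (5 mol %), CH2Cl2, −78 °C; pyridine quench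
Reagents that add atoms: 1,2-bis(trimethylsilyloxy)ethane, C[Si](C)(C)OCCO[Si](C)(C)C
Why: Noyori ketalisation works at −78 °C without protic acid or water, so the tertiary allylic C4 silyl ether, whose crowded oxygen is not silylated at this temperature, does not ionise and C5=C6 does not move.

Step 13
Reactants: 22 ketal
Product: 24 6α-alcohol with H5α (5S,6S; trans ring fusion), via alkylborane 23 (not isolated)
Conditions: BH3·THF, THF, 0 °C → rt; then 3 M NaOH, 30% H2O2, 0 °C
Reagents that add atoms: hydrogen peroxide, OO
Why: Brown hydroboration–oxidation puts boron on the less substituted C6 and adds H and B syn, expected from the α face because the C15 methyl on C1 and the silyloxy group on C4 flank C5 on the β face while the α-isopropyl group can turn its methine hydrogen toward the alkene (compare 5-ene steroids), and oxidation with retention gives H5α and O6α together.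

Step 14
Reactants: 25 4-hydroxybenzoic acid
Product: 27 4-(tert-butyldimethylsilyloxy)benzoic acid, via silyl ester 26 (not isolated)
Conditions: TBSCl (2.2 equiv), imidazole, DMF, rt; then AcOH–THF–H2O, rt
Reagents that add atoms: tert-butyldimethylsilyl chloride, CC(C)(C)[Si](C)(C)Cl
Why: Double silylation followed by selective hydrolysis of the far more labile silyl ester is the standard way to mask only the phenol.

Step 15
Reactants: 24 6α-alcohol; 27 4-(tert-butyldimethylsilyloxy)benzoic acid
Product: 28 C6 4-(silyloxy)benzoate ketal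
Conditions: DCC, DMAP, CH2Cl2, rt → 40 °C
Reagents that add atoms: 4-(tert-butyldimethylsilyloxy)benzoic acid (27), OC(=O)c1ccc(O[Si](C)(C)C(C)(C)C)cc1
Why: Steglich esterification through the acylpyridinium ion acylates the only free hydroxyl group with retention at C6, this type of hindered C6 carbinol being known to accept aroyl groups under carbodiimide–DMAP activation.

Step 16
Reactants: 28 ester ketal
Product: 29 C9 keto ester
Conditions: PPTS, acetone–H2O (9:1), 55 °C
Reagents that add atoms: water, O
Why: Mild acid-catalysed ketal hydrolysis is now safe because C4–O is no longer allylic, and the hindered tertiary silyl ether, the aryl silyl ether and the ester stand pyridinium tosylate.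

Step 17
Reactants: 29 keto ester; 30 N,N-dimethylmethyleneiminium iodide (Eschenmoser's salt)
Product: 34 C8-methylene C9 ketone, via lithium enolate 31 (not isolated), via Mannich base 32 (not isolated), via ammonium iodide 33 (not isolated)
Conditions: LiN(iPr)2, THF, −78 °C; 30, −78 °C → rt; MeI, CH2Cl2, rt; DBU, CH2Cl2, 0 °C
Reagents that add atoms: N,N-dimethylmethyleneiminium iodide, C=[N+](C)C.[I-]
Why: Kinetic deprotonation takes a C8 hydrogen rather than the neopentyl C10 hydrogens next to quaternary C1, the enolate is aminomethylated (Mannich reaction) and N-methylation followed by base-induced β-elimination gives the exocyclic enone, the short cold enolate stage sparing the electron-rich aroate and the transient C8 centre vanishing.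

Step 18
Reactants: 34 exocyclic enone
Product: 35 9β-allylic alcohol (9R; epimer of the target at C9)
Conditions: NaBH4, CeCl3·7H2O, MeOH–CH2Cl2, −78 °C
Reagents that add atoms: none
Why: Luche reduction gives clean 1,2-addition, and in the chair-like ring B that keeps the s-cis enone nearly planar the axial C15 methyl lies 1,3 over the β face of C9, so hydride is expected from the open α face and the hydroxyl group ends up β.

Step 19
Reactants: 35 9β-allylic alcohol
Product: 36 9α-(4-nitrobenzoate) (9S)
Conditions: 4-O2NC6H4CO2H, PPh3, DIAD, toluene, 0 °C → rt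
Reagents that add atoms: 4-nitrobenzoic acid, OC(=O)c1ccc(cc1)[N+](=O)[O-]
Why: In the Mitsunobu reaction the oxyphosphonium group on the crowded β face is displaced by SN2 from the open α face with inversion to the target configuration, the acidic nitrobenzoic acid being the usual partner for hindered alcohols and O4 and O6 being blocked.

Step 20
Reactants: 36 9α-(4-nitrobenzoate)
Product: 37 O4-triethylsilyl ferugin (9α-OH and phenol free)
Conditions: K2CO3, MeOH, 0 °C
Reagents that add atoms: none
Why: In this base-mediated transesterification the electron-poor nitrobenzoate is methanolysed quickly with acyl–oxygen cleavage (C9 retained) and the aryl silyl ether falls off at the same time, and the resulting phenoxide deactivates the hindered C6 ester, which therefore stays.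

Step 21
Reactants: 37 O4-triethylsilyl ferugin
Product: 38 ferugin
Conditions: HF·pyridine, pyridine, THF, 0 °C → rt
Reagents that add atoms: none
Why: Buffered fluoride desilylation, driven by Si–F bond formation, frees the tertiary C4 alcohol without base, so neither acyl migration nor isomerisation of the allylic alcohol is expected and no stereocentre is touched.

Compound list
1 | (S)-terpinen-4-ol | CC1=CC[C@](O)(C(C)C)CC1 | starting material
2 | (S)-terpinen-4-yl triethylsilyl ether | CC1=CC[C@](O[Si](CC)(CC)CC)(C(C)C)CC1 | intermediate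
3 | C1–Cx epoxide of 2, oxirane O trans to OSiEt3 | C[C@]12CC[C@@](O[Si](CC)(CC)CC)(C(C)C)C[C@H]1O2 | intermediate
4 | hydroxy selenide (C1–OH, Cx–SePh, trans) | C[C@]1(O)CC[C@@](O[Si](CC)(CC)CC)(C(C)C)C[C@@H]1[Se]c2ccccc2 | intermediate
5 | selenoxide of 4 | C[C@]1(O)CC[C@@](O[Si](CC)(CC)CC)(C(C)C)C[C@@H]1[Se](=O)c2ccccc2 | intermediate
6 | 4-isopropyl-1-methyl-4-(triethylsilyloxy)cyclohex-2-en-1-ol, OH trans to OSiEt3 | C[C@]1(O)CC[C@@](O[Si](CC)(CC)CC)(C(C)C)C=C1 | intermediate
7 | ozonide of 6 (trioxolane carbons fixed by the bridge) | C[C@]1(O)CC[C@@](O[Si](CC)(CC)CC)(C(C)C)C2OOC1O2 | intermediate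
8 | hydroxy dialdehyde (Cx and C5 aldehydes) | C[C@@](O)(C=O)CC[C@@](O[Si](CC)(CC)CC)(C(C)C)C=O | intermediate
9 | (R)-2-isopropyl-5-oxo-2-(triethylsilyloxy)hexanal | O=C[C@](O[Si](CC)(CC)CC)(C(C)C)CCC(C)=O | intermediate
10 | dimethyl (1-diazo-2-oxopropyl)phosphonate | COP(=O)(OC)C(=[N+]=[N-])C(C)=O | starting material
11 | (R)-5-ethynyl-6-methyl-5-(triethylsilyloxy)heptan-2-one | C#C[C@](O[Si](CC)(CC)CC)(C(C)C)CCC(C)=O | intermediate
12 | diethyl [2-(methoxy(methyl)amino)-2-oxoethyl]phosphonate | CCOP(=O)(CC(=O)N(C)OC)OCC | starting material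
13 | (2E,6R)-6-ethynyl-N-methoxy-N,3,7-trimethyl-6-(triethylsilyloxy)oct-2-enamide | C#C[C@](O[Si](CC)(CC)CC)(C(C)C)CC/C(C)=C/C(=O)N(C)OC | intermediate
14 | methylmagnesium bromide | C[Mg]Br | starting material
15 | magnesium hemiaminal chelate (alkyne also magnesiated) | Br[Mg]C#C[C@](O[Si](CC)(CC)CC)(C(C)C)CC/C(C)=C/C(C)(O[Mg]Br)N(C)OC | intermediate
16 | (3E,7R)-7-ethynyl-4,8-dimethyl-7-(triethylsilyloxy)non-3-en-2-one | C#C[C@](O[Si](CC)(CC)CC)(C(C)C)CC/C(C)=C/C(C)=O | intermediate
17 | 2-(tert-butyldimethylsilyloxy)-1,3-diene of 16 | C#C[C@](O[Si](CC)(CC)CC)(C(C)C)CC/C(C)=C/C(=C)O[Si](C)(C)C(C)(C)C | intermediate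
18 | diiodomethane | ICI | starting material
19 | yne–vinylcyclopropane, O4-TES, O9-TBS, (R,E) | C#C[C@](O[Si](CC)(CC)CC)(C(C)C)CC/C(C)=C/C1(O[Si](C)(C)C(C)(C)C)CC1 | intermediate
20 | (1R,4R)-bicyclic diene, C5=C6 and C9=C10(OTBS) | C1CC=C2[C@](C)(CC[C@@]2(O[Si](CC)(CC)CC)C(C)C)C=C1O[Si](C)(C)C(C)(C)C | intermediate
21 | C9 ketone, C5=C6 | O=C1CCC=C2[C@](C)(CC[C@@]2(O[Si](CC)(CC)CC)C(C)C)C1 | intermediate
22 | C9 ethylene ketal of 21 | C1COC2(O1)CCC=C3[C@](C)(CC[C@@]3(O[Si](CC)(CC)CC)C(C)C)C2 | intermediate
23 | C6α alkylborane, H5α | C1COC2(O1)CC[C@H](B)[C@@H]3[C@](C)(CC[C@@]3(O[Si](CC)(CC)CC)C(C)C)C2 | intermediate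
24 | 6α-alcohol, H5α, ketal | C1COC2(O1)CC[C@H](O)[C@@H]3[C@](C)(CC[C@@]3(O[Si](CC)(CC)CC)C(C)C)C2 | intermediate
25 | 4-hydroxybenzoic acid | O=C(O)c1ccc(O)cc1 | starting material
26 | tert-butyldimethylsilyl 4-(tert-butyldimethylsilyloxy)benzoate | CC(C)(C)[Si](C)(C)OC(=O)c1ccc(O[Si](C)(C)C(C)(C)C)cc1 | intermediate
27 | 4-(tert-butyldimethylsilyloxy)benzoic acid | OC(=O)c1ccc(O[Si](C)(C)C(C)(C)C)cc1 | intermediate
28 | C6 4-(silyloxy)benzoate, C9 ketal | C1COC2(O1)CC[C@H](OC(=O)c4ccc(O[Si](C)(C)C(C)(C)C)cc4)[C@@H]3[C@](C)(CC[C@@]3(O[Si](CC)(CC)CC)C(C)C)C2 | intermediate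
29 | C9 keto ester | O=C1CC[C@H](OC(=O)c3ccc(O[Si](C)(C)C(C)(C)C)cc3)[C@@H]2[C@](C)(CC[C@@]2(O[Si](CC)(CC)CC)C(C)C)C1 | intermediate
30 | N,N-dimethylmethyleneiminium iodide | C=[N+](C)C.[I-] | starting material
31 | C8=C9 lithium enolate of 29 | [Li]OC1=CC[C@H](OC(=O)c3ccc(O[Si](C)(C)C(C)(C)C)cc3)[C@@H]2[C@](C)(CC[C@@]2(O[Si](CC)(CC)CC)C(C)C)C1 | intermediate
32 | C8 (dimethylamino)methyl ketone (C8 epimers) | CN(C)CC1C[C@H](OC(=O)c3ccc(O[Si](C)(C)C(C)(C)C)cc3)[C@@H]2[C@](C)(CC[C@@]2(O[Si](CC)(CC)CC)C(C)C)CC1=O | intermediate
33 | trimethylammonium iodide of 32 | C[N+](C)(C)CC1C[C@H](OC(=O)c3ccc(O[Si](C)(C)C(C)(C)C)cc3)[C@@H]2[C@](C)(CC[C@@]2(O[Si](CC)(CC)CC)C(C)C)CC1=O.[I-] | intermediate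
34 | C8-methylene C9 ketone | C=C1C[C@H](OC(=O)c3ccc(O[Si](C)(C)C(C)(C)C)cc3)[C@@H]2[C@](C)(CC[C@@]2(O[Si](CC)(CC)CC)C(C)C)CC1=O | intermediate
35 | 9β-allylic alcohol (9R) | C=C1C[C@H](OC(=O)c3ccc(O[Si](C)(C)C(C)(C)C)cc3)[C@@H]2[C@](C)(CC[C@@]2(O[Si](CC)(CC)CC)C(C)C)C[C@H]1O | intermediate
36 | 9α-(4-nitrobenzoate) (9S) | C=C1C[C@H](OC(=O)c3ccc(O[Si](C)(C)C(C)(C)C)cc3)[C@@H]2[C@](C)(CC[C@@]2(O[Si](CC)(CC)CC)C(C)C)C[C@@H]1OC(=O)c1ccc(cc1)[N+](=O)[O-] | intermediate
37 | O4-triethylsilyl ferugin | C=C1C[C@H](OC(=O)c3ccc(O)cc3)[C@@H]2[C@](C)(CC[C@@]2(O[Si](CC)(CC)CC)C(C)C)C[C@@H]1O | intermediate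
38 | ferugin (1R,4R,5S,6S,9S) | C=C1C[C@H](OC(=O)c2ccc(O)cc2)[C@@H]2[C@](C)(CC[C@@]2(O)C(C)C)C[C@@H]1O | target

Total step count: 21. Longest linear sequence: 20 (steps 1–13 and 15–21; step 14 is a one-step side branch).

Steps most likely to fail

Step 10. Insertion at the fully substituted alkene terminus may be slow, so that alkyne oligomerisation takes over. The remote C4 centre may also discriminate only weakly between the two faces of C1=C10. The fallback gives up substrate control and hands the face selection to a chiral ligand. Compound 19 is cyclised with cationic monovalent rhodium carrying BINAP, [Rh((R)-BINAP)]SbF6 or its (S) form, in ClCH2CH2Cl at 40–70 °C. This is the known enantioselective version of the same cycloaddition and it is also more reactive. Both ligand hands are tried and the one matched with C4 is kept. The fallback sets out from 19 and comes back at 20 without any new compound.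

Step 13. Borane may add only sluggishly to an alkene carbon flanked by two quaternary centres, and forcing conditions may open the ketal reductively. The α-isopropyl group may also erode the preference for the α face. The fallback drops the ketal and carries C9 as a β-silyl ether, which survives forcing conditions and puts a third bulky group on the β face.
- It sets out from 21, which is reduced (NaBH4, MeOH, 0 °C; hydride anti to C15) to the 9β-alcohol F1.
- Silylation (TESCl, imidazole, DMF) gives the bis(triethylsilyl) ether F2.
- BH3·SMe2 in THF at 40 °C and then NaOH/H2O2 give the 6α-alcohol F3.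
- Steglich esterification with 27 gives the C6 ester F4.
- PPTS in MeOH at 0 °C frees only the secondary silyl ether to give the 9β-hydroxy ester F5.
- Dess–Martin oxidation brings the sequence back at 29.

Step 19. Attack of the carboxylate at the exposed methylene terminus (SN2′) and loss of the activated hydroxyl group to a conjugated diene may compete with direct displacement. The fallback uses the allylic transposition on purpose.
- It sets out from 35, which is O-sulfenylated (PhSCl, Et3N, THF, −78 °C).
- The sulfenate rearranges at once by the Mislow–Evans [2,3] shift to the C14 allylic sulfoxide F6, which has a C8=C9 alkene.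
- Warmed with Et2NH in MeOH, the sulfoxide re-equilibrates with its C9 sulfenates, which the amine intercepts.
- Oxygen should return to C9 over the open α face and restore the exocyclic methylene, giving the 9α-alcohol F7.
- HF·pyridine then removes both silyl groups, and the sequence comes back at 38.

Further compounds
F0 | step 10 | none | none
F1 | step 13 | 9β-alcohol from 21 | C1CC=C2[C@](C)(CC[C@@]2(O[Si](CC)(CC)CC)C(C)C)C[C@H]1O
F2 | step 13 | O4,O9-bis(triethylsilyl) ether | C1CC=C2[C@](C)(CC[C@@]2(O[Si](CC)(CC)CC)C(C)C)C[C@H]1O[Si](CC)(CC)CC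
F3 | step 13 | 6α-alcohol, H5α, 9β-OTES | C1C[C@H](O)[C@@H]2[C@](C)(CC[C@@]2(O[Si](CC)(CC)CC)C(C)C)C[C@H]1O[Si](CC)(CC)CC
F4 | step 13 | C6 4-(silyloxy)benzoate, 9β-OTES | C1C[C@H](OC(=O)c3ccc(O[Si](C)(C)C(C)(C)C)cc3)[C@@H]2[C@](C)(CC[C@@]2(O[Si](CC)(CC)CC)C(C)C)C[C@H]1O[Si](CC)(CC)CC
F5 | step 13 | 9β-hydroxy C6 ester | C1C[C@H](OC(=O)c3ccc(O[Si](C)(C)C(C)(C)C)cc3)[C@@H]2[C@](C)(CC[C@@]2(O[Si](CC)(CC)CC)C(C)C)C[C@H]1O
F6 | step 19 | C14 phenyl sulfoxide, C8=C9 alkene | O=S(c1ccccc1)CC1=CC[C@@]2(C)CC[C@@](O[Si](CC)(CC)CC)(C(C)C)[C@@H]2[C@@H](OC(=O)c2ccc(O[Si](C)(C)C(C)(C)C)cc2)C1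
F7 | step 19 | 9α-allylic alcohol, both silyl groups in place | C=C1C[C@H](OC(=O)c3ccc(O[Si](C)(C)C(C)(C)C)cc3)[C@@H]2[C@](C)(CC[C@@]2(O[Si](CC)(CC)CC)C(C)C)C[C@@H]1O
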